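**Retrosynthetic overview**

1. Numbering (eunicellane type): cyclohexane C1, C10–C14; tetrahydrofuran C1, C2, O, C9, C10; oxonane O, C2–C9; oxepane C1, C2, C3, O, C16, C15, C14. The target comes from tetracyclic alcohol 34 by late C4 acetylation, C11/C12 adjustment on the C11=C12 alkene, C11 esterification and C7 methylenation.
2. Key disconnection: 34 is an isomer of the monocyclic oxonane 32. An intramolecular Diels–Alder reaction (bonds C1–C10 and C13–C14) closes the cyclohexene and the tetrahydrofuran; the C16 hydroxyl then opens the C3–C4 epoxide at C3, which closes the oxepane last and frees the C4 hydroxyl.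
3. Enabling feature: O16 hangs on C15–C14 and C3 is joined through C2 to C1. While C1=C14 is an E double bond, a seven-membered ring through it would be a trans-cycloheptene, so the hydroxy epoxide is inert; once the cycloaddition makes C1 and C14 sp3 and trans, O16 lies anti to the C3–O epoxide bond.
4. 32 comes from (Z)-oxonene 23 (ring-closing metathesis at C3=C4, then reagent-controlled epoxidation) with two arms: C1 aldehyde plus sulfone 7 (C14–C16, carries C15) and C10 aldehyde plus two Wittig reactions. 23 comes from an acyclic ether whose C2 centre is set by CBS reduction and whose C9 centre is set by auxiliary-controlled glycolate alkylation.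
5. Ring order: oxonane, then cyclohexene and tetrahydrofuran together, then oxepane.

Key step: step 24

Remark: C17 is the methyl on C15, C18 the methyl on C3, C19 the exocyclic CH2 on C7, C20 the methyl on C12; the ester side chain read from the SMILES is (R)-2-hydroxyoctanoate.
Remark: 4, 8, 11, 15 and the L-fructose-derived epoxidation ketone are taken as purchasable.

**Route**

Step 1
Reactants: 1 prop-2-yn-1-ol
Product: 2 hex-5-en-2-yn-1-ol
Conditions: allyl bromide, CuI (cat.), K2CO3, NaI (cat.), DMF, rt
Reagents that add atoms: allyl bromide, C=CCBr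
Why: copper acetylide allylation of the terminal alkyne should give the skipped enyne without touching the hydroxyl.

Step 2
Reactants: 2 hex-5-en-2-yn-1-ol
Product: 3 1-iodohex-5-en-2-yne
Conditions: I2, PPh3, imidazole, CH2Cl2, 0 °C
Reagents that add atoms: iodine, II
Why: Appel-type iodination converts the propargylic alcohol into the reactive iodide under neutral conditions.

Step 3
Reactants: 4 (R)-3-bromo-2-methylpropan-1-ol
Product: 5 (R)-2-methyl-3-[(1-phenyltetrazol-5-yl)sulfanyl]propan-1-ol
Conditions: 1-phenyl-1H-tetrazole-5-thiol, K2CO3, acetone, 50 °C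
Reagents that add atoms: 1-phenyl-1H-tetrazole-5-thiol, Sc1nnnn1-c1ccccc1
Why: SN2 thioetherification of the primary bromide; the stereocentre (later C15) comes from the chiral pool and is not touched.

Step 4
Reactants: 5 (R)-2-methyl-3-[(1-phenyltetrazol-5-yl)sulfanyl]propan-1-ol
Product: 6 silyl ether of 5
Conditions: tert-butyldimethylsilyl chloride, imidazole, CH2Cl2, rt
Reagents that add atoms: tert-butyldimethylsilyl chloride, CC(C)(C)[Si](C)(C)Cl
Why: standard silylation of the primary alcohol (the later O16).

Step 5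
Reactants: 6 silyl ether of 5
Product: 7 (R)-sulfone (C14–C16 fragment)
Conditions: (NH4)6Mo7O24·4H2O (cat.), 30% H2O2, EtOH, 0 °C → rt
Reagents that add atoms: hydrogen peroxide, OO
Why: molybdate-catalysed sulfide-to-sulfone oxidation gives the Julia–Kocienski reagent and tolerates the silyl ether.

Step 6
Reactants: 8 (R)-2-hydroxyoctanoic acid
Product: 10 (R)-2-(tert-butyldimethylsilyloxy)octanoic acid, via bis-silyl derivative 9 (not isolated)
Conditions: tert-butyldimethylsilyl chloride (2.5 equiv), imidazole, DMF, rt; then K2CO3, MeOH/THF/H2O, rt; mild acid work-up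
Reagents that add atoms: tert-butyldimethylsilyl chloride, CC(C)(C)[Si](C)(C)Cl
Why: exhaustive silylation followed by selective solvolysis of the labile silyl ester leaves the secondary silyl ether, and the stereocentre is not involved.

Step 7
Reactants: 11 2-(benzyloxy)-N-methoxy-N-methylacetamide
Product: 12 1-(benzyloxy)-3-methylbut-3-en-2-one
Conditions: isopropenylmagnesium bromide, THF, 0 °C; cold aq. HCl quench
Reagents that add atoms: isopropenylmagnesium bromide, CC(=C)[Mg]Br
Why: Weinreb ketone synthesis, in which the chelated tetrahedral intermediate prevents over-addition.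

Step 8
Reactants: 12 1-(benzyloxy)-3-methylbut-3-en-2-one
Product: 13 (S)-1-(benzyloxy)-3-methylbut-3-en-2-ol
Conditions: (S)-2-methyl-CBS-oxazaborolidine (20 mol %), catecholborane, PhMe, −78 °C
Reagents that add atoms: none
Why: Corey–Bakshi–Shibata reduction in which the isopropenyl group acts as the large substituent, so the (S)-catalyst should deliver hydride to give the (S)-carbinol (C2 of the target).

Step 9
Reactants: 13 (S)-1-(benzyloxy)-3-methylbut-3-en-2-ol
Product: 14 [(S)-1-(benzyloxy)-3-methylbut-3-en-2-yl]oxyacetic acid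
Conditions: NaH (3 equiv), bromoacetic acid, THF, 0 °C → rt
Reagents that add atoms: bromoacetic acid, OC(=O)CBr
Why: Williamson etherification of the sodium alkoxide with sodium bromoacetate; the benzyl ether was chosen because it cannot migrate under these conditions.

Step 10
Reactants: 14 [(S)-1-(benzyloxy)-3-methylbut-3-en-2-yl]oxyacetic acid; 15 (S)-4-benzyl-1,3-oxazolidin-2-one
Product: 17 glycolate imide, via mixed pivalic anhydride 16 (not isolated)
Conditions: pivaloyl chloride, Et3N, THF, −20 °C; then LiCl, 15, rt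
Reagents that add atoms: pivaloyl chloride, CC(C)(C)C(Cl)=O (its atoms stay in 16 only)
Why: mixed-anhydride N-acylation of the oxazolidinone installs the auxiliary that will control C9.

Step 11
Reactants: 17 glycolate imide; 3 1-iodohex-5-en-2-yne
Product: 19 C9-alkylated imide (9R), via sodium enolate 18 (not isolated)
Conditions: NaN(SiMe3)2, THF, −78 °C; then 3, −78 → −45 °C
Reagents that add atoms: sodium bis(trimethylsilyl)amide, [Na+].C[Si](C)(C)[N-][Si](C)(C)C (sodium stays in 18 only)
Why: auxiliary-controlled glycolate enolate alkylation, in which the chelated Z-enolate is attacked by the propargylic iodide on the face opposite the benzyl group, setting C9 as R.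

Step 12
Reactants: 19 C9-alkylated imide (9R)
Product: 20 methyl (R)-2-{[(S)-1-(benzyloxy)-3-methylbut-3-en-2-yl]oxy}oct-7-en-4-ynoate
Conditions: NaOMe (0.3 equiv), MeOH, 0 °C
Reagents that add atoms: methanol, CO
Why: methoxide transesterification of the activated imide releases the auxiliary at a temperature where the alkoxy-substituted C9 should not epimerize.

Step 13
Reactants: 20 methyl (R)-2-{[(S)-1-(benzyloxy)-3-methylbut-3-en-2-yl]oxy}oct-7-en-4-ynoate
Product: 21 C7 keto ester (4-oxooct-7-enoate)
Conditions: NaAuCl4·2H2O (5 mol %), EtOH/H2O (4:1), rt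
Reagents that add atoms: water, O
Why: carbonyl-assisted alkyne hydration, in which 5-exo-dig attack of the ester carbonyl oxygen on the gold-activated alkyne places the ketone at C7 (γ to the ester) and not at C6.

Step 14
Reactants: 21 C7 keto ester
Product: 22 C7 dioxolane diene
Conditions: 1,2-bis(trimethylsilyloxy)ethane, TMSOTf (cat.), CH2Cl2, −78 → −20 °C
Reagents that add atoms: 1,2-bis(trimethylsilyloxy)ethane, C[Si](C)(C)OCCO[Si](C)(C)C
Why: aprotic Noyori-type ketalization masks the β-alkoxy ketone without base (no β-elimination), so that C7 stays inert to the later hydride, ylide, peroxide and borane steps.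

Step 15
Reactants: 22 C7 dioxolane diene
Product: 23 (Z)-oxonene
Conditions: second-generation Grubbs catalyst (10 mol %), CH2Cl2 (2 mM), 40 °C
Reagents that add atoms: none
Why: ring-closing metathesis of the only two alkenes (the vinyl group loads the catalyst, which closes onto the isopropenyl group) should give the trisubstituted C3=C4 alkene; the ring enforces Z geometry, and the ether gauche preference and the ketal Thorpe–Ingold effect favour closure.

Step 16
Reactants: 23 (Z)-oxonene
Product: 24 (3S,4S)-epoxy oxonane benzyl ether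
Conditions: L-fructose-derived Shi ketone (30 mol %), KHSO5 (as Oxone), K2CO3, Bu4NHSO4, MeCN/CH2(OMe)2/aq. Na2B4O7 buffer, 0 °C
Reagents that add atoms: potassium peroxymonosulfate, [K+].[O-]S(=O)(=O)OO
Why: Shi epoxidation of the only alkene through the spiro transition state; this catalyst enantiomer should deliver oxygen to the face of C3=C4 opposite to the one that O16 must later attack, setting C4 and the epoxide carbon C3.

Step 17
Reactants: 24 (3S,4S)-epoxy oxonane benzyl ether
Product: 25 epoxy oxonane C1 alcohol
Conditions: H2 (1 atm), Pd/C, EtOAc, rt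
Reagents that add atoms: none
Why: hydrogenolysis of the benzyl ether at a stage with no alkene present; the non-benzylic trisubstituted epoxide, ester and ketal should be inert.

Step 18
Reactants: 25 epoxy oxonane C1 alcohol
Product: 26 epoxy oxonane C1 aldehyde
Conditions: Dess–Martin periodinane, NaHCO3, CH2Cl2, 0 °C → rt
Reagents that add atoms: none
Why: buffered Dess–Martin oxidation gives the α-alkoxy aldehyde without epimerizing C2 and is used at once, which also forestalls lactonization of the hydroxy ester.

Step 19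
Reactants: 7 (R)-sulfone (C14–C16 fragment); 26 epoxy oxonane C1 aldehyde
Product: 28 E-alkenyl ester, via potassium sulfonyl carbanion 27 (not isolated)
Conditions: KN(SiMe3)2, DME, −60 °C; then 26, −60 °C → rt
Reagents that add atoms: potassium bis(trimethylsilyl)amide, [K+].C[Si](C)(C)[N-][Si](C)(C)C (potassium stays in 27 only)
Why: Julia–Kocienski olefination with the phenyltetrazolyl sulfone (potassium counter-ion, polar solvent) should give the E C1=C14 alkene and carries the C15 stereocentre in unchanged.

Step 20
Reactants: 28 E-alkenyl ester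
Product: 29 C10 aldehyde
Conditions: iBu2AlH (1.1 equiv), CH2Cl2, −78 °C; Rochelle salt work-up
Reagents that add atoms: none
Why: half-reduction of the α-alkoxy ester through its stable chelated tetrahedral aluminate; epoxide, ketal and silyl ether tolerate −78 °C.

Step 21
Reactants: 29 C10 aldehyde
Product: 30 E-enone
Conditions: 1-(triphenylphosphoranylidene)propan-2-one, CH2Cl2, rt → 40 °C
Reagents that add atoms: 1-(triphenylphosphoranylidene)propan-2-one, CC(=O)C=P(c1ccccc1)(c1ccccc1)c1ccccc1
Why: Wittig reaction with a stabilized ylide gives the E C10=C11 enone under neutral conditions that do not epimerize C9.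

Step 22
Reactants: 30 E-enone
Product: 31 tetraene silyl ether
Conditions: Ph3PCH3Br, KOtBu, THF, 0 °C; then 30, 0 °C
Reagents that add atoms: methyltriphenylphosphonium bromide, C[P+](c1ccccc1)(c1ccccc1)c1ccccc1.[Br-]
Why: Wittig methylenation of the enone carbonyl (1,2-addition) turns it into the 2-methyl-1,3-diene C10=C11–C12(C20)=C13.

Step 23
Reactants: 31 tetraene silyl ether
Product: 32 tetraene alcohol
Conditions: Bu4NF, AcOH (buffer), THF, 0 °C
Reagents that add atoms: none
Why: fluoride desilylation frees O16, which cannot yet reach the epoxide because any ring through the E C1=C14 bond would be a trans-cycloheptene.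

Step 24
Reactants: 32 tetraene alcohol
Product: 34 tetracyclic alcohol, via Diels–Alder adduct 33 (not isolated)
Conditions: PhMe (5 mM), BHT (cat.), 110 °C; then 0 °C, camphorsulfonic acid (10 mol %), CH2Cl2
Reagents that add atoms: none
Why: Heating should bring the C9 diene and the C2 dienophile together in a type 1 intramolecular Diels–Alder reaction (three-atom C9–O–C2 tether), a concerted suprafacial [4+2] that forms C1–C10 and C13–C14 and so closes the cyclohexene and, as the tether ring, the cis-fused tetrahydrofuran; catalytic acid then triggers SN2-like opening of the protonated C3–C4 epoxide at its tertiary carbon C3 by O16, a 7-exo-tet closure that completes the oxepane. The closest known reaction types are the intramolecular Diels–Alder reaction of 2,9-cis-disubstituted oxonane tetraenes and the acid-catalysed hydroxy-epoxide cyclization used for oxepanes in polyether synthesis. C1, C10 and C14 are set in the cycloaddition: the E dienophile places C15 trans to C2, and the cis arrangement of the two arms on the oxonane should force the exo transition state on the face away from the medium ring, giving H1 and H10 cis to each other and trans to H2 and H9. C3 is set by inversion of the (3S)-epoxide carbon, C4 keeps the epoxide oxygen as its free hydroxyl, and C15 arrives unchanged from sulfone 7. The step needs no epoxide opening before the cycloaddition (secured by the E C1=C14 bond, which forbids a seven-membered ring), attack at C3 and not C4 (secured by the tertiary centre and the 7-exo over 8-endo preference), and survival of the dioxolane (secured by anhydrous catalytic acid).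

Step 25
Reactants: 34 tetracyclic alcohol
Product: 35 tetracyclic C4 acetate
Conditions: Ac2O, DMAP, Et3N, CH2Cl2, rt
Reagents that add atoms: acetic anhydride, CC(=O)OC(C)=O
Why: DMAP-catalysed acetylation of the only free hydroxyl installs the C4 acetate.

Step 26
Reactants: 35 tetracyclic C4 acetate
Product: 37 11-epi alcohol (11R,12S), via C11 alkylborane 36 (not isolated)
Conditions: BH3·THF, THF, 0 °C → rt; then NaBO3·4H2O, H2O, rt
Reagents that add atoms: borane, B (boron stays in 36 only); sodium perborate, [Na+].O[B-](O)(O)OO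
Why: hydroboration–oxidation of the only alkene adds H and B syn from the face carrying H1 and H10 (the other face is blocked by the cis-fused tetrahydrofuran with C9 pseudoaxial), boron going to the less substituted C11; this sets C12 with its methyl on the hindered face, while the C11 hydroxyl is on the wrong face and is corrected in the next two steps.

Step 27
Reactants: 37 11-epi alcohol (11R,12S)
Product: 38 C11 ketone (12S)
Conditions: Dess–Martin periodinane, NaHCO3, CH2Cl2, 0 °C
Reagents that add atoms: none
Why: non-basic Dess–Martin oxidation should give the ketone without epimerizing the contra-thermodynamic axial C12 methyl.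

Step 28
Reactants: 38 C11 ketone (12S)
Product: 39 C11 alcohol (11S,12S)
Conditions: NaBH4, CeCl3·7H2O, MeOH, −78 → −40 °C
Reagents that add atoms: none
Why: borohydride reduction in which hydride should add from the H1/H10 face, because the other face of the carbonyl is flanked by the axial C12 methyl and the axial C9, giving the equatorial 11S alcohol; cerium chloride keeps the medium non-basic.

Step 29
Reactants: 39 C11 alcohol (11S,12S); 10 (R)-2-(tert-butyldimethylsilyloxy)octanoic acid
Product: 40 C11 ester silyl ether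
Conditions: EDC·HCl, DMAP, CH2Cl2, rt
Reagents that add atoms: none
Why: Steglich esterification of the hindered secondary alcohol with the silyl-protected acid, which cannot self-condense.

Step 30
Reactants: 40 C11 ester silyl ether
Product: 41 C7 ketone
Conditions: PPTS, acetone/H2O (9:1), 55 °C
Reagents that add atoms: water, O
Why: mild acid hydrolysis of the dioxolane leaves the acetate, the ester, the secondary silyl ether and the three ring ethers intact.

Step 31
Reactants: 41 C7 ketone
Product: 42 C7 methylene silyl ether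
Conditions: Zn, CH2Br2, TiCl4, THF/CH2Cl2, 0 °C → rt
Reagents that add atoms: dibromomethane, BrCBr
Why: Lombardo methylenation is non-basic, so the β-alkoxy ketone should not eliminate the C9 ether oxygen, and it does not attack the two esters.

Step 32
Reactants: 42 C7 methylene silyl ether
Product: 43 CNP0132024.3
Conditions: HF·pyridine, pyridine/THF, 0 °C → rt
Reagents that add atoms: none
Why: buffered fluoride desilylation frees the side-chain hydroxyl without acyl migration or ester cleavage.

**Compound list**

1 | prop-2-yn-1-ol | C#CCO | starting material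
2 | hex-5-en-2-yn-1-ol | OCC#CCC=C | intermediate
3 | 1-iodohex-5-en-2-yne | ICC#CCC=C | intermediate
4 | (R)-3-bromo-2-methylpropan-1-ol | OC[C@@H](C)CBr | starting material
5 | (R)-2-methyl-3-[(1-phenyltetrazol-5-yl)sulfanyl]propan-1-ol | OC[C@@H](C)CSc1nnnn1-c1ccccc1 | intermediate
6 | silyl ether of 5: 5-{[(R)-3-(tert-butyldimethylsilyloxy)-2-methylpropyl]sulfanyl}-1-phenyltetrazole | CC(C)(C)[Si](C)(C)OC[C@@H](C)CSc1nnnn1-c1ccccc1 | intermediate
7 | (R)-sulfone (C14–C16 fragment): 5-{[(R)-3-(tert-butyldimethylsilyloxy)-2-methylpropyl]sulfonyl}-1-phenyltetrazole | CC(C)(C)[Si](C)(C)OC[C@@H](C)CS(=O)(=O)c1nnnn1-c1ccccc1 | intermediate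
8 | (R)-2-hydroxyoctanoic acid | CCCCCC[C@@H](O)C(O)=O | starting material
9 | bis-silyl derivative: tert-butyldimethylsilyl (R)-2-(tert-butyldimethylsilyloxy)octanoate | CCCCCC[C@@H](O[Si](C)(C)C(C)(C)C)C(=O)O[Si](C)(C)C(C)(C)C | intermediate
10 | (R)-2-(tert-butyldimethylsilyloxy)octanoic acid | CCCCCC[C@@H](O[Si](C)(C)C(C)(C)C)C(O)=O | intermediate
11 | 2-(benzyloxy)-N-methoxy-N-methylacetamide | CON(C)C(=O)COCc1ccccc1 | starting material
12 | 1-(benzyloxy)-3-methylbut-3-en-2-one | CC(=C)C(=O)COCc1ccccc1 | intermediate
13 | (S)-1-(benzyloxy)-3-methylbut-3-en-2-ol | C=C(C)[C@H](O)COCc1ccccc1 | intermediate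
14 | [(S)-1-(benzyloxy)-3-methylbut-3-en-2-yl]oxyacetic acid | C=C(C)[C@H](OCC(O)=O)COCc1ccccc1 | intermediate
15 | (S)-4-benzyl-1,3-oxazolidin-2-one | O=C1N[C@@H](Cc2ccccc2)CO1 | starting material
16 | mixed pivalic anhydride of 14 | C=C(C)[C@H](OCC(=O)OC(=O)C(C)(C)C)COCc1ccccc1 | intermediate
17 | glycolate imide: (S)-4-benzyl-3-acyl oxazolidinone of 14 | C=C(C)[C@H](OCC(=O)N1[C@@H](Cc2ccccc2)COC1=O)COCc1ccccc1 | intermediate
18 | sodium Z-enolate of 17 | C=C(C)[C@H](O/C=C(\[O-])N1[C@@H](Cc2ccccc2)COC1=O)COCc1ccccc1.[Na+] | intermediate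
19 | C9-alkylated imide (9R): 17 carrying a hex-5-en-2-ynyl group on the glycolate carbon | C=C(C)[C@H](O[C@H](CC#CCC=C)C(=O)N1[C@@H](Cc2ccccc2)COC1=O)COCc1ccccc1 | intermediate
20 | methyl (R)-2-{[(S)-1-(benzyloxy)-3-methylbut-3-en-2-yl]oxy}oct-7-en-4-ynoate | C=C(C)[C@H](O[C@H](CC#CCC=C)C(=O)OC)COCc1ccccc1 | intermediate
21 | C7 keto ester: methyl (R)-2-{[(S)-1-(benzyloxy)-3-methylbut-3-en-2-yl]oxy}-4-oxooct-7-enoate | C=C(C)[C@H](O[C@H](CC(=O)CCC=C)C(=O)OC)COCc1ccccc1 | intermediate
22 | C7 dioxolane diene: ethylene ketal of 21 | C=C(C)[C@H](O[C@H](CC1(CCC=C)OCCO1)C(=O)OC)COCc1ccccc1 | intermediate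
23 | (Z)-oxonene: nine-membered ether with C3=C4 (methyl on C3), C7 dioxolane, CH2OBn on C2 and CO2Me on C9, 2,9-cis | C/C1=C/CCC2(OCCO2)C[C@H](C(=O)OC)O[C@@H]1COCc1ccccc1 | intermediate
24 | (3S,4S)-epoxy oxonane benzyl ether: cis-epoxide of 23 | C[C@]12O[C@H]1CCC3(OCCO3)C[C@H](C(=O)OC)O[C@@H]2COCc1ccccc1 | intermediate
25 | epoxy oxonane C1 alcohol | C[C@]12O[C@H]1CCC3(OCCO3)C[C@H](C(=O)OC)O[C@@H]2CO | intermediate
26 | epoxy oxonane C1 aldehyde | C[C@]12O[C@H]1CCC3(OCCO3)C[C@H](C(=O)OC)O[C@@H]2C=O | intermediate
27 | potassium sulfonyl carbanion of 7 | CC(C)(C)[Si](C)(C)OC[C@@H](C)[CH-]S(=O)(=O)c1nnnn1-c1ccccc1.[K+] | intermediate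
28 | E-alkenyl ester: 26 with C1 turned into the E C1=C14 alkene bearing (15S)-CH(CH3)CH2OTBS | C[C@]12O[C@H]1CCC3(OCCO3)C[C@H](C(=O)OC)O[C@@H]2/C=C/[C@H](C)CO[Si](C)(C)C(C)(C)C | intermediate
29 | C10 aldehyde | C[C@]12O[C@H]1CCC3(OCCO3)C[C@H](C=O)O[C@@H]2/C=C/[C@H](C)CO[Si](C)(C)C(C)(C)C | intermediate
30 | E-enone (C10=C11 E, C12 methyl ketone) | C[C@]12O[C@H]1CCC3(OCCO3)C[C@H](/C=C/C(C)=O)O[C@@H]2/C=C/[C@H](C)CO[Si](C)(C)C(C)(C)C | intermediate
31 | tetraene silyl ether (E diene on C9, E dienophile on C2) | C[C@]12O[C@H]1CCC3(OCCO3)C[C@H](/C=C/C(C)=C)O[C@@H]2/C=C/[C@H](C)CO[Si](C)(C)C(C)(C)C | intermediate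
32 | tetraene alcohol (free C16 hydroxyl) | C[C@]12O[C@H]1CCC3(OCCO3)C[C@H](/C=C/C(C)=C)O[C@@H]2/C=C/[C@H](C)CO | intermediate
33 | Diels–Alder adduct: tricyclic (cyclohexene, tetrahydrofuran, oxonane) C3–C4 epoxide with free C16 hydroxyl | C1COC2(O1)CC[C@@H]3O[C@]3(C)[C@@H]4O[C@H](C2)[C@H]5C=C(C)C[C@H]([C@H](C)CO)[C@@H]45 | intermediate
34 | tetracyclic alcohol: oxepane closed, C4 hydroxyl, C11=C12 alkene, C7 dioxolane | C1COC2(O1)CC[C@H](O)[C@@]3(C)OC[C@@H](C)[C@H]4CC(C)=C[C@H]5[C@@H]4[C@H]3O[C@@H]5C2 | intermediate
35 | tetracyclic C4 acetate | C1COC2(O1)CC[C@H](OC(C)=O)[C@@]3(C)OC[C@@H](C)[C@H]4CC(C)=C[C@H]5[C@@H]4[C@H]3O[C@@H]5C2 | intermediate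
36 | C11 alkylborane | C1COC2(O1)CC[C@H](OC(C)=O)[C@@]3(C)OC[C@@H](C)[C@H]4C[C@H](C)[C@@H](B)[C@H]5[C@@H]4[C@H]3O[C@@H]5C2 | intermediate
37 | 11-epi alcohol (11R,12S) | C1COC2(O1)CC[C@H](OC(C)=O)[C@@]3(C)OC[C@@H](C)[C@H]4C[C@H](C)[C@@H](O)[C@H]5[C@@H]4[C@H]3O[C@@H]5C2 | intermediate
38 | C11 ketone (12S) | C1COC2(O1)CC[C@H](OC(C)=O)[C@@]3(C)OC[C@@H](C)[C@H]4C[C@H](C)C(=O)[C@H]5[C@@H]4[C@H]3O[C@@H]5C2 | intermediate
39 | C11 alcohol (11S,12S) | C1COC2(O1)CC[C@H](OC(C)=O)[C@@]3(C)OC[C@@H](C)[C@H]4C[C@H](C)[C@H](O)[C@H]5[C@@H]4[C@H]3O[C@@H]5C2 | intermediate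
40 | C11 ester silyl ether: (R)-2-(tert-butyldimethylsilyloxy)octanoate of 39 | C1COC2(O1)CC[C@H](OC(C)=O)[C@@]3(C)OC[C@@H](C)[C@H]4C[C@H](C)[C@H](OC(=O)[C@H](O[Si](C)(C)C(C)(C)C)CCCCCC)[C@H]5[C@@H]4[C@H]3O[C@@H]5C2 | intermediate
41 | C7 ketone | O=C1CC[C@H](OC(C)=O)[C@@]2(C)OC[C@@H](C)[C@H]3C[C@H](C)[C@H](OC(=O)[C@H](O[Si](C)(C)C(C)(C)C)CCCCCC)[C@H]4[C@@H]3[C@H]2O[C@@H]4C1 | intermediate
42 | C7 methylene silyl ether | C=C1CC[C@H](OC(C)=O)[C@@]2(C)OC[C@@H](C)[C@H]3C[C@H](C)[C@H](OC(=O)[C@H](O[Si](C)(C)C(C)(C)C)CCCCCC)[C@H]4[C@@H]3[C@H]2O[C@@H]4C1 | intermediate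
43 | CNP0132024.3 | C=C1CC[C@H](OC(C)=O)[C@@]2(C)OC[C@@H](C)[C@H]3C[C@H](C)[C@H](OC(=O)[C@H](O)CCCCCC)[C@H]4[C@@H]3[C@H]2O[C@@H]4C1 | target

**Count and risks**

Total step count: 32. Longest linear sequence: 26 steps (steps 7–32, from 11 to 43).

Steps most likely to fail:

Step 24. The unactivated C1=C14 dienophile may add too slowly, so that the hydroxy epoxide degrades (hydride shift to a C4 ketone, elimination to an allylic alcohol) before or instead of ring closure, or the cycloaddition may lose facial control. The fallback is a stepwise sequence with a carbonyl-activated dienophile; it sets out from 25 and comes back to the route at 33. The C1 hydroxyl of 25 is silylated (tert-butyldimethylsilyl chloride, imidazole) to silyl ether F1, and iBu2AlH at −78 °C gives C10 aldehyde F2. Wittig reaction with 1-(triphenylphosphoranylidene)propan-2-one gives E-enone F3, and methylenation with Ph3P=CH2 gives diene F4. Bu4NF frees C1 alcohol F5, and Dess–Martin oxidation gives C1 aldehyde F6. A second Wittig reaction with the same acetonyl ylide gives enone tetraene F7, whose activated dienophile should undergo the intramolecular Diels–Alder reaction near room temperature to tricyclic methyl ketone F8. Methylenation gives isopropenyl compound F9. Hydroboration of its 1,1-disubstituted alkene with the enantiomer of diisopinocampheylborane that delivers hydrogen to the Si face of C15 (reagent control), then NaBO3, should give 33, which is closed to 34 with camphorsulfonic acid as in the second stage of step 24.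

Step 16. Catalyst control may be too weak against the facial bias of the medium ring, so that oxygen is delivered to the face of C3=C4 on the side of the C1 substituent. The fallback sets out from 23 and comes back at 24: N-bromosuccinimide in aqueous THF should place bromine on the face the ring prefers and water on C3 from the other face, giving bromohydrin F10, and K2CO3 in MeOH then closes the epoxide by displacement of bromide, which puts the epoxide oxygen on the face opposite to the one attacked first and gives 24.

Step 13. Regiocontrol of the hydration may be lost (water adding at C6 to give the δ-keto ester) or the gold catalyst may engage the enyne units. The fallback sets out from 20 and comes back at 21: saponification (LiOH, THF/H2O, 0 °C) gives alkynoic acid F11, AuCl-catalysed 5-exo-dig cycloisomerization (K2CO3, MeCN) gives the (Z)-γ-alkylidene butyrolactone F12 with oxygen fixed on C7, and methanolysis (MeOH, DMAP cat.) opens the enol lactone to keto ester 21.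

**Further compounds**

F1 | step 24 | silyl ether of 25 (C1 OTBS, C10 methyl ester) | C[C@]12O[C@H]1CCC3(OCCO3)C[C@H](C(=O)OC)O[C@@H]2CO[Si](C)(C)C(C)(C)C
F2 | step 24 | C10 aldehyde with C1 OTBS | C[C@]12O[C@H]1CCC3(OCCO3)C[C@H](C=O)O[C@@H]2CO[Si](C)(C)C(C)(C)C
F3 | step 24 | E-enone with C1 OTBS | C[C@]12O[C@H]1CCC3(OCCO3)C[C@H](/C=C/C(C)=O)O[C@@H]2CO[Si](C)(C)C(C)(C)C
F4 | step 24 | diene with C1 OTBS | C[C@]12O[C@H]1CCC3(OCCO3)C[C@H](/C=C/C(C)=C)O[C@@H]2CO[Si](C)(C)C(C)(C)C
F5 | step 24 | diene C1 alcohol | C[C@]12O[C@H]1CCC3(OCCO3)C[C@H](/C=C/C(C)=C)O[C@@H]2CO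
F6 | step 24 | diene C1 aldehyde | C[C@]12O[C@H]1CCC3(OCCO3)C[C@H](/C=C/C(C)=C)O[C@@H]2C=O
F7 | step 24 | enone tetraene (activated dienophile) | C[C@]12O[C@H]1CCC3(OCCO3)C[C@H](/C=C/C(C)=C)O[C@@H]2/C=C/C(C)=O
F8 | step 24 | tricyclic methyl ketone (acetyl on C14) | C1COC2(O1)CC[C@@H]3O[C@]3(C)[C@@H]4O[C@H](C2)[C@H]5C=C(C)C[C@H](C(C)=O)[C@@H]45
F9 | step 24 | tricyclic isopropenyl compound | C1COC2(O1)CC[C@@H]3O[C@]3(C)[C@@H]4O[C@H](C2)[C@H]5C=C(C)C[C@H](C(C)=C)[C@@H]45
F10 | step 16 | bromohydrin (C3 hydroxyl, C4 bromide, anti) | C[C@]1(O)[C@H](Br)CCC2(OCCO2)C[C@H](C(=O)OC)O[C@@H]1COCc1ccccc1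
F11 | step 13 | alkynoic acid from 20 | C=C(C)[C@H](O[C@H](CC#CCC=C)C(O)=O)COCc1ccccc1
F12 | step 13 | (Z)-γ-alkylidene butyrolactone | C=C(C)[C@H](O[C@@H]1C/C(=C/CC=C)OC1=O)COCc1ccccc1
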